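**Retrosynthetic overview**

1. Feature: number each A ring C1 (aroyl-bearing), C2 (OH), C3 (bridge-bearing), C4 (OMe), C5 (H), C6 (OH). Then C2–C3–CH2–C3′–C2′ across the two A rings is one five-carbon glutaryl chain, and C4–C5–C6 of each ring is a three-carbon malonyl unit.
2. Endgame: target ⇐ hydrogenolysis of the two B-ring benzyl ethers ⇐ O-methylation of the C4 hydroxyl (para to the aroyl group) on each A ring of a methylene-bridged bis(aroylphloroglucinol).
3. Key disconnection: C3–C4 and C1–C6 of both A rings (four C–C bonds, two rings at once) ⇒ a glutaryl-linked 1,9-diarylnonane-1,3,7,9-tetraone, reacting as its tetrakis(silyl) bis-dienol ether, plus two malonyl dichlorides. Lactone (pyrone) closure is tolerated, because Mg(OMe)2 in the same flask converts it into the arene.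
4. Tetraone ⇐ twofold acylation of the lithium enolate of the B-ring methyl ketone by the bis-Weinreb amide of glutaric acid. The amide replaces a glutarate diester because the mono-adduct of a diester can close to a 2-aroylcyclohexane-1,3-dione. Ketone ⇐ orcacetophenone by 4-O-benzylation and 2-O-methylation.
5. Ring order: the B rings are bought, the bridge carbon arrives inside the glutaryl unit, and both A rings are formed last and together in the key step.

Key step: step 5

Assumption: the target has no stereogenic element (the SMILES carries no stereodescriptor and the molecule is achiral), so no step needs stereocontrol; compounds 1, 4 and 7 are taken as purchasable.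

**Step 1**
Reactants: 1 2′,4′-dihydroxy-6′-methylacetophenone
Product: 2 1-[4-(benzyloxy)-2-hydroxy-6-methylphenyl]ethan-1-one
Conditions: BnBr (1.05 equiv), K2CO3, acetone, reflux
Reagents that add atoms: benzyl bromide, BrCc1ccccc1
Why: Williamson ether synthesis; the 2-hydroxyl is tied up in a hydrogen bond to the acetyl carbonyl, so carbonate deprotonates and benzylates the para 4-hydroxyl selectively.

**Step 2**
Reactants: 2 1-[4-(benzyloxy)-2-hydroxy-6-methylphenyl]ethan-1-one
Product: 3 1-[4-(benzyloxy)-2-methoxy-6-methylphenyl]ethan-1-one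
Conditions: MeI (excess), K2CO3, DMF, 50 °C
Reagents that add atoms: iodomethane, CI
Why: Williamson O-methylation of the remaining, chelated phenol under more forcing conditions; carbonate is too weak a base to C-methylate the hindered methyl ketone.

**Step 3**
Reactants: 4 glutaryl dichloride
Product: 5 N1,N5-dimethoxy-N1,N5-dimethylpentanediamide
Conditions: MeNH(OMe)·HCl (2.2 equiv), pyridine, CH2Cl2, 0 → 20 °C
Reagents that add atoms: N,O-dimethylhydroxylamine hydrochloride, CNOC.Cl
Why: Acylation of a secondary amine by an acid chloride (Weinreb amide formation); the amine has a single N–H, so no imide can form.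

**Step 4**
Reactants: 3 1-[4-(benzyloxy)-2-methoxy-6-methylphenyl]ethan-1-one (2.4 equiv); 5 N1,N5-dimethoxy-N1,N5-dimethylpentanediamide
Product: 6 1,9-bis[4-(benzyloxy)-2-methoxy-6-methylphenyl]nonane-1,3,7,9-tetraone
Conditions: LiHMDS, THF, −78 °C; then 5, −78 → 0 °C; cold 1 M HCl
Reagents that add atoms: none
Why: Claisen-type acylation of a ketone lithium enolate by a Weinreb amide at both ends; the di-ortho-substituted aryl ketone cannot self-condense, and the weakly electrophilic amide, unlike a glutarate ester, leaves no acylating group that the first-formed diketonate could attack in a Dieckmann closure to a 2-aroylcyclohexane-1,3-dione.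

**Step 5**
Reactants: 6 1,9-bis[4-(benzyloxy)-2-methoxy-6-methylphenyl]nonane-1,3,7,9-tetraone; 7 malonyl dichloride (3 equiv)
Product: 10 bis{3-[4-(benzyloxy)-2-methoxy-6-methylbenzoyl]-2,4,6-trihydroxyphenyl}methane, via tetrakis(trimethylsilyl) bis-dienol ether 8 (not isolated), via bis(4-hydroxy-2-pyrone) 9 (not isolated)
Conditions: TMSOTf (4.2 equiv), Et3N, Et2O, 0 → 20 °C, ammonium salt layer removed, volatiles evaporated; crude 8 added slowly to 7, CH2Cl2, −78 → 0 °C; MeOH; Mg(OMe)2 (excess), MeOH, 50 °C; 1 M HCl
Reagents that add atoms: trimethylsilyl trifluoromethanesulfonate, C[Si](C)(C)OS(=O)(=O)C(F)(F)F (its silyl groups are carried only by intermediate 8)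
Why: Proposed new method: each 1-aryl-1,3-bis(silyloxy)diene of 8 should be C-acylated at its terminal carbon C3 by one acid chloride of 7 (vinylogous Mukaiyama-type acylation, bond C3–C4), and the pendant β-keto acid chloride, probably as its acylketene, is then captured within the same unit, by C1 directly or more likely by the C2 enol oxygen in a 6-exo-trig lactonisation to the 6-aroylmethyl-4-hydroxy-2-pyrone 9. Mg(OMe)2 in methanol then opens each lactone to the magnesium chelate of a 3,5,7-triketo ester, whose diketone carbon C1 attacks the ester carbon C6 in a 6-exo-trig Claisen (Dieckmann-type) closure (bond C1–C6), and tautomerisation of the trione to the hydrogen-bonded aroylphloroglucinol makes the closure irreversible, so that O-closed and C-closed material converge on 10. The closest known reactions are the Effenberger annulation of enol ethers with malonyl dichloride (pyrones and 1,3,5-triones), the terminal acylation of 1,3-bis(silyloxy)dienes by acid chlorides and the Mg(OMe)2-mediated Claisen recyclisation of 6-(2-oxoalkyl)-4-hydroxy-2-pyrones to acylphloroglucinols; their twofold use on an aroyl diketone whose two units are joined through one CH2 has no precedent. No stereocentre is formed. The step needs terminal-before-central acylation, which is inherent in the diene; closure inside each diketone unit and not onto C3′ of the other diene across the bridge, which the slow addition of 8 to excess 7 at −78 °C is meant to secure by acylating both termini before either chain can reach across; and Claisen instead of aldol cyclisation, which the substrate secures because the aroyl carbonyl that a C5 carbanion would have to attack is shielded by its ortho-methoxy and ortho-methyl groups.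

**Step 6**
Reactants: 10 bis{3-[4-(benzyloxy)-2-methoxy-6-methylbenzoyl]-2,4,6-trihydroxyphenyl}methane
Product: 11 bis{3-[4-(benzyloxy)-2-methoxy-6-methylbenzoyl]-2,4-dihydroxy-6-methoxyphenyl}methane
Conditions: Me2SO4 (2.1 equiv), K2CO3 (2.2 equiv), acetone, 0 → 20 °C
Reagents that add atoms: dimethyl sulfate, COS(=O)(=O)OC
Why: Williamson O-methylation with one equivalent of base and of a hard methylating agent per ring: the C4 hydroxyl, para to the aroyl carbonyl, is the most acidic phenol and the only one that is never hydrogen-bonded to the ketone, so its phenoxide should form and react first, as in the known selective 4-O-methylation of 2,4,6-trihydroxyaryl ketones.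

**Step 7**
Reactants: 11 bis{3-[4-(benzyloxy)-2-methoxy-6-methylbenzoyl]-2,4-dihydroxy-6-methoxyphenyl}methane
Product: 12 digriseophene A, bis[2,4-dihydroxy-3-(4-hydroxy-2-methoxy-6-methylbenzoyl)-6-methoxyphenyl]methane
Conditions: H2 (1 atm), 10% Pd/C, EtOAc, 20 °C
Reagents that add atoms: none
Why: Catalytic hydrogenolysis of aryl benzyl ethers; the tetra-ortho-substituted, chelated diaryl ketones and the aryl methyl ethers should not be touched at 1 atm and room temperature.

**Compound list**

1 | 2′,4′-dihydroxy-6′-methylacetophenone | CC(=O)c1c(C)cc(O)cc1O | starting material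
2 | 1-[4-(benzyloxy)-2-hydroxy-6-methylphenyl]ethan-1-one | CC(=O)c1c(C)cc(OCc2ccccc2)cc1O | intermediate
3 | 1-[4-(benzyloxy)-2-methoxy-6-methylphenyl]ethan-1-one | CC(=O)c1c(C)cc(OCc2ccccc2)cc1OC | intermediate
4 | glutaryl dichloride (pentanedioyl dichloride) | O=C(Cl)CCCC(=O)Cl | starting material
5 | N1,N5-dimethoxy-N1,N5-dimethylpentanediamide | CON(C)C(=O)CCCC(=O)N(C)OC | intermediate
6 | 1,9-bis[4-(benzyloxy)-2-methoxy-6-methylphenyl]nonane-1,3,7,9-tetraone | O=C(CC(=O)CCCC(=O)CC(=O)c1c(C)cc(OCc2ccccc2)cc1OC)c1c(C)cc(OCc2ccccc2)cc1OC | intermediate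
7 | malonyl dichloride | O=C(Cl)CC(=O)Cl | starting material
8 | 1,9-bis[4-(benzyloxy)-2-methoxy-6-methylphenyl]-1,3,7,9-tetrakis(trimethylsilyloxy)nona-1,3,6,8-tetraene (double-bond geometry not defined; formed in the flask in step 5) | C[Si](C)(C)OC(=CC(O[Si](C)(C)C)=CCC=C(O[Si](C)(C)C)C=C(O[Si](C)(C)C)c1c(C)cc(OCc2ccccc2)cc1OC)c1c(C)cc(OCc2ccccc2)cc1OC | intermediate
9 | 5,5′-methylenebis(6-{2-[4-(benzyloxy)-2-methoxy-6-methylphenyl]-2-oxoethyl}-4-hydroxy-2H-pyran-2-one) (formed in the flask in step 5) | O=C(CC1=C(CC2=C(CC(=O)c3c(C)cc(OCc4ccccc4)cc3OC)OC(=O)C=C2O)C(O)=CC(=O)O1)c1c(C)cc(OCc2ccccc2)cc1OC | intermediate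
10 | bis{3-[4-(benzyloxy)-2-methoxy-6-methylbenzoyl]-2,4,6-trihydroxyphenyl}methane | Oc1cc(O)c(C(=O)c2c(C)cc(OCc3ccccc3)cc2OC)c(O)c1Cc1c(O)cc(O)c(C(=O)c2c(C)cc(OCc3ccccc3)cc2OC)c1O | intermediate
11 | bis{3-[4-(benzyloxy)-2-methoxy-6-methylbenzoyl]-2,4-dihydroxy-6-methoxyphenyl}methane | COc1cc(O)c(C(=O)c2c(C)cc(OCc3ccccc3)cc2OC)c(O)c1Cc1c(OC)cc(O)c(C(=O)c2c(C)cc(OCc3ccccc3)cc2OC)c1O | intermediate
12 | digriseophene A | COc1cc(O)c(C(=O)c2c(C)cc(O)cc2OC)c(O)c1Cc1c(OC)cc(O)c(C(=O)c2c(C)cc(O)cc2OC)c1O | target

**Totals**

Total step count: 7.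
Longest linear sequence: 6 steps (1 → 2 → 3 → 6 → 10 → 11 → 12; steps 1, 2, 4, 5, 6, 7).

**Steps most likely to fail**

(1) Step 5, the step that bears the label. Three things may go wrong. One malonyl unit may bridge the terminal carbons C3 and C3′ of the two dienes, giving a six-membered ring across the CH2. The bifunctional acid chloride may link molecules into oligomers. Under Mg(OMe)2 the two halves may condense with each other through the 1,5-relationship of the C2 and C2′ carbonyls instead of closing to arenes.

The fallback uses only known reactions and a malonyl donor with a single acid chloride, so no second acylating site is present while the termini react. It sets out from tetraone 6, which is silylated to 8 as in step 5. Terminal C-acylation of both bis(silyloxy)dienes with methyl malonyl chloride (methyl 3-chloro-3-oxopropanoate, 2.4 equiv, CH2Cl2, −78 → 20 °C, aqueous work-up) should give the bis(triketo ester) dimethyl 4,6-bis{3-[4-(benzyloxy)-2-methoxy-6-methylphenyl]-3-oxopropanoyl}-3,7-dioxononanedioate F1 as a mixture of diastereomers and enol forms. The base-mediated Claisen cyclisation of 3,5,7-triketo esters to acylphloroglucinols (Mg(OMe)2, MeOH, 50 °C; 1 M HCl) then closes C1–C6 on both sides. Closure onto the fully substituted C3′ would be reversible and cannot aromatise. The fallback comes back to the route at 10.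

(2) Step 6. Site selectivity may be lost: methylation may run on to the C6 hydroxyl, begin at an ortho hydroxyl, or take place on carbon at C5 of the electron-rich ring.

The fallback fixes the methyl groups before the arene exists. It sets out from bis-pyrone 9, which is isolated for this purpose after the methanol quench of step 5. The pyrone 4-hydroxyls are vinylogous carboxylic acids and by far the most acidic sites. O-Methylation (Me2SO4, 2.1 equiv, K2CO3, acetone, 20 °C) should give 5,5′-methylenebis(6-{2-[4-(benzyloxy)-2-methoxy-6-methylphenyl]-2-oxoethyl}-4-methoxy-2H-pyran-2-one) F2. The pyrone 4-oxygen is the one that becomes the A-ring C4 oxygen. Methoxide ring opening and Claisen recyclisation of the 4-methoxy-6-(2-oxoalkyl)-2-pyrone (Mg(OMe)2, MeOH, 50 °C; 1 M HCl) should therefore give the 2,6-dihydroxy-4-methoxyaryl ketone pattern without any choice among phenols. The fallback comes back to the route at 11.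

(3) Step 4. The second acylation may stall at the mono-adduct, because a ketone enolate adds only slowly to a Weinreb amide. The tetraone is a 1,5-diketone flanked by two acidic methylenes and may undergo intramolecular aldol condensation during a long basic reaction or work-up.

The fallback uses the aryl ketone as an acetylide, so that no enolisable diketone exists until the last operation. It sets out from ketone 3. Enol phosphate formation (LDA, ClP(O)(OEt)2, THF, −78 °C) gives diethyl 1-[4-(benzyloxy)-2-methoxy-6-methylphenyl]ethenyl phosphate F3, which is not isolated. Elimination with further LDA gives 5-(benzyloxy)-2-ethynyl-1-methoxy-3-methylbenzene F4. Its lithium acetylide (n-BuLi, THF, −78 °C) should add once to each amide group of 5 and give, after acidic quench, the bis-ynone 1,9-bis[4-(benzyloxy)-2-methoxy-6-methylphenyl]nona-1,8-diyne-3,7-dione F5. Conjugate addition of pyrrolidine (EtOH, 20 °C) gives 1,9-bis[4-(benzyloxy)-2-methoxy-6-methylphenyl]-1,9-di(pyrrolidin-1-yl)nona-1,8-diene-3,7-dione F6 (alkene geometry not defined). Mild hydrolysis (aqueous oxalic acid, THF, 20 °C) then gives the tetraone. The fallback comes back to the route at 6.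

**Further compounds**

F1 | step 5 | dimethyl 4,6-bis{3-[4-(benzyloxy)-2-methoxy-6-methylphenyl]-3-oxopropanoyl}-3,7-dioxononanedioate (diastereomer mixture) | COC(=O)CC(=O)C(CC(C(=O)CC(=O)OC)C(=O)CC(=O)c1c(C)cc(OCc2ccccc2)cc1OC)C(=O)CC(=O)c1c(C)cc(OCc2ccccc2)cc1OC
F2 | step 6 | 5,5′-methylenebis(6-{2-[4-(benzyloxy)-2-methoxy-6-methylphenyl]-2-oxoethyl}-4-methoxy-2H-pyran-2-one) | O=C(CC1=C(CC2=C(CC(=O)c3c(C)cc(OCc4ccccc4)cc3OC)OC(=O)C=C2OC)C(OC)=CC(=O)O1)c1c(C)cc(OCc2ccccc2)cc1OC
F3 | step 4 | diethyl 1-[4-(benzyloxy)-2-methoxy-6-methylphenyl]ethenyl phosphate | C=C(OP(=O)(OCC)OCC)c1c(C)cc(OCc2ccccc2)cc1OC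
F4 | step 4 | 5-(benzyloxy)-2-ethynyl-1-methoxy-3-methylbenzene | C#Cc1c(C)cc(OCc2ccccc2)cc1OC
F5 | step 4 | 1,9-bis[4-(benzyloxy)-2-methoxy-6-methylphenyl]nona-1,8-diyne-3,7-dione | O=C(CCCC(=O)C#Cc1c(C)cc(OCc2ccccc2)cc1OC)C#Cc1c(C)cc(OCc2ccccc2)cc1OC
F6 | step 4 | 1,9-bis[4-(benzyloxy)-2-methoxy-6-methylphenyl]-1,9-di(pyrrolidin-1-yl)nona-1,8-diene-3,7-dione | O=C(CCCC(=O)C=C(N1CCCC1)c1c(C)cc(OCc2ccccc2)cc1OC)C=C(N1CCCC1)c1c(C)cc(OCc2ccccc2)cc1OC
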